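The aryl–CH2 bond C4–C4a of the isochromanone (C1 carbonyl, O2, C3 stereocentre; ring A is its benzene ring) is the disconnection. C4a is meta to both ring A oxygens and closed to electrophiles, but its neighbour C5 is the most nucleophilic ring carbon and C6 bears oxygen. Iodine at C5 therefore serves as a relay: in one Catellani operation palladium travels via norbornene to C4a–H, the ester-tethered bromide alkylates C4a and closes the lactone, and hydride termination returns C5–H. The precursor is (R)-1-bromopropan-2-yl 5-iodo-2,4-dimethoxy-3-methylbenzoate. The chromone is attached last at C5 through an ortho-quinone methide.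

Key step: step 3

Remark: the stereocentre of the target (C3) is read as (R). (R)-1-Bromopropan-2-ol is taken as a catalogue compound; it is otherwise one operation from (R)-propylene oxide and HBr.

Step 1
Reactants: 1 2,4-dimethoxy-3-methylbenzoic acid
Product: 2 5-iodo-2,4-dimethoxy-3-methylbenzoic acid
Conditions: NIS (1.05 equiv), CF3CO2H (cat.), MeCN, 0 °C to rt
Reagents that add atoms: N-iodosuccinimide, O=C1CCC(=O)N1I
Why: Electrophilic aromatic iodination should go only to C5, which is ortho to the 4-methoxy and para to the 2-methoxy group, whereas C6 is meta to both.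

Step 2
Reactants: 2 5-iodo-2,4-dimethoxy-3-methylbenzoic acid; 3 (R)-1-bromopropan-2-ol
Product: 4 (R)-1-bromopropan-2-yl 5-iodo-2,4-dimethoxy-3-methylbenzoate
Conditions: DCC (1.1 equiv), DMAP (0.1 equiv), CH2Cl2, 0 °C to rt
Reagents that add atoms: none
Why: Steglich esterification acylates the secondary hydroxyl without breaking the C–O bond of the stereocentre, so the (R) configuration of 3 is carried unchanged into the ester.

Step 3
Reactants: 4 (R)-1-bromopropan-2-yl 5-iodo-2,4-dimethoxy-3-methylbenzoate
Product: 5 (R)-6,8-dimethoxy-3,7-dimethylisochroman-1-one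
Conditions: Pd(OAc)2 (10 mol %), tri(2-furyl)phosphine (20 mol %), norbornene (2 equiv), Cs2CO3 (3 equiv), i-PrB(OH)2 (2 equiv), MeCN, 85 °C, 0.01 M
Reagents that add atoms: none
Why: Zerovalent palladium inserts into the C5–I bond, norbornene insertion and carbonate-assisted palladation of the only free ortho C–H (C4a) give an aryl–norbornyl palladacycle, the tethered primary C–Br adds to it in an SN2-type oxidative addition to a tetravalent palladium centre, and C(sp2)–C(sp3) reductive elimination forms the C4–C4a bond before norbornene is extruded and the C5–Pd bond is reduced by hydride transfer from the isopropyl group of the boronic acid (transmetalation, β-hydride elimination, C–H reductive elimination). The closest known reaction type is the Catellani ortho-alkylation of aryl iodides with ipso hydride termination, including its ring-forming variants in which the alkyl halide is tethered meta to iodine. The lactone ring is closed as a formal 6-exo-tet alkylation of C4 by the aryl carbon C4a, passing through a seven-membered palladacycle. No stereocentre is formed: C3 comes from 3 and none of its bonds is touched. The step needs site selectivity, which the C6 methoxy group secures by blocking the second ortho position. It also needs ring closure to run ahead of early ipso reduction and of intermolecular alkylation, which fast norbornene insertion, the slow secondary-alkyl boron hydride donor and high dilution are expected to secure.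

Step 4
Reactants: 5 (R)-6,8-dimethoxy-3,7-dimethylisochroman-1-one
Product: 6 (R)-6,8-dihydroxy-3,7-dimethylisochroman-1-one
Conditions: BBr3 (4 equiv), CH2Cl2, −78 °C to rt; then H2O
Reagents that add atoms: none
Why: Lewis-acid cleavage of both aryl methyl ethers (BBr3 demethylation) should leave the lactone and the C3 stereocentre untouched at or below room temperature.

Step 5
Reactants: 7 noreugenin (5,7-dihydroxy-2-methyl-4H-chromen-4-one)
Product: 8 eugenin (5-hydroxy-7-methoxy-2-methyl-4H-chromen-4-one)
Conditions: MeI (1.1 equiv), K2CO3 (1.1 equiv), acetone, reflux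
Reagents that add atoms: iodomethane, CI
Why: Williamson O-methylation should take only the 7-hydroxyl, because the 5-hydroxyl is hydrogen-bonded to the C4 carbonyl and far less acidic.

Step 6
Reactants: 8 eugenin
Product: 9 6-[(dimethylamino)methyl]-5-hydroxy-7-methoxy-2-methyl-4H-chromen-4-one
Conditions: CH2(NMe2)2 (1.5 equiv), 1,4-dioxane, 100 °C
Reagents that add atoms: bis(dimethylamino)methane, CN(C)CN(C)C
Why: Mannich aminomethylation of 5-hydroxy-7-alkoxychromones is delivered ortho to the only free phenol, which places the CH2 unit on C6 and not on C8.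

Step 7
Reactants: 6 (R)-6,8-dihydroxy-3,7-dimethylisochroman-1-one; 9 6-[(dimethylamino)methyl]-5-hydroxy-7-methoxy-2-methyl-4H-chromen-4-one
Product: 11 CNP0180307.1, via ortho-quinone methide 10 (not isolated)
Conditions: 6 (1.5 equiv), DMF, 120 °C, N2 stream
Reagents that add atoms: none
Why: Thermal loss of dimethylamine from 9 gives the ortho-quinone methide 10, to which C5 of 6 (the only unsubstituted ring A carbon, ortho and para to the two hydroxyls) should add in a Friedel–Crafts-type conjugate addition that rearomatises both rings and does not touch C3.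

Compound list
1 | 2,4-dimethoxy-3-methylbenzoic acid | COc1ccc(C(=O)O)c(OC)c1C | starting material
2 | 5-iodo-2,4-dimethoxy-3-methylbenzoic acid | COc1c(I)cc(C(=O)O)c(OC)c1C | intermediate
3 | (R)-1-bromopropan-2-ol | C[C@@H](O)CBr | starting material
4 | (R)-1-bromopropan-2-yl 5-iodo-2,4-dimethoxy-3-methylbenzoate | C[C@@H](OC(=O)c1cc(I)c(OC)c(C)c1OC)CBr | intermediate
5 | (R)-6,8-dimethoxy-3,7-dimethylisochroman-1-one | C[C@@H]1Cc2cc(OC)c(C)c(OC)c2C(=O)O1 | intermediate
6 | (R)-6,8-dihydroxy-3,7-dimethylisochroman-1-one | C[C@@H]1Cc2cc(O)c(C)c(O)c2C(=O)O1 | intermediate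
7 | noreugenin (5,7-dihydroxy-2-methyl-4H-chromen-4-one) | Cc1cc(=O)c2c(O)cc(O)cc2o1 | starting material
8 | eugenin (5-hydroxy-7-methoxy-2-methyl-4H-chromen-4-one) | COc1cc(O)c2c(c1)oc(C)cc2=O | intermediate
9 | 6-[(dimethylamino)methyl]-5-hydroxy-7-methoxy-2-methyl-4H-chromen-4-one | COc1cc2oc(C)cc(=O)c2c(O)c1CN(C)C | intermediate
10 | 7-methoxy-2-methyl-6-methylidene-4H-chromene-4,5(6H)-dione (ortho-quinone methide, not isolated) | C=C1C(OC)=CC2=C(C1=O)C(=O)C=C(C)O2 | intermediate
11 | CNP0180307.1, (3R)-6,8-dihydroxy-5-[(5-hydroxy-7-methoxy-2-methyl-4-oxo-4H-chromen-6-yl)methyl]-3,7-dimethylisochroman-1-one | COc1cc2oc(C)cc(=O)c2c(O)c1Cc1c(O)c(C)c(O)c2c1C[C@@H](C)OC2=O | target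

Total step count: 7. Longest linear sequence: 5 steps (steps 1, 2, 3, 4, 7).

Steps most likely to fail

Step 3. The seven-membered palladacycle that carries the bromide to palladium may form too slowly through the ester tether. Intermolecular alkylation, early reduction of the C5–Pd bond before ring closure, or base-induced loss of HBr from the bromo ester could then take over. The fallback sets out from 1 and comes back at 5, so steps 1 and 2 are not needed. Compound 1 is heated with (R)-propylene oxide, Pd(OAc)2, N-acetyl-tert-leucine and KOAc in (CF3)2CHOH at 75 °C. Carboxylate-directed palladation by divalent palladium at the C6–H bond of 1 (the later C4a) and opening of the epoxide at its CH2 terminus leave the stereocentre untouched. This should give (R)-6-(2-hydroxypropyl)-2,4-dimethoxy-3-methylbenzoic acid F1, which lactonises in the flask to 5.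

Step 7. The quinone methide may condense with itself or alkylate oxygen instead of carbon, and the liberated amine may open the lactone or the pyranone at 120 °C. The fallback sets out from 9 and comes back at 11. Compound 9 is oxidised with hexamethylenetetramine in aqueous AcOH at 100 °C (Sommelet-type) to 5-hydroxy-7-methoxy-2-methyl-4-oxo-4H-chromene-6-carbaldehyde F2. F2 and 6 are then treated with CF3CO2H and Et3SiH in CH2Cl2 at 0 °C to rt. Friedel–Crafts hydroxyalkylation at C5 of 6 should give the diarylmethanol F3 (both configurations at the carbinol carbon), which is ionised and reduced by the silane in the flask to 11.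

Step 6. Aminomethylation may go to C8 or occur twice. The fallback sets out from 8 and comes back at 10. Compound 8 is iodinated with benzyltrimethylammonium dichloroiodate (BnNMe3ICl2) and CaCO3 in CH2Cl2–MeOH, a reagent that attacks 5-hydroxy-7-alkoxychromones ortho to the free hydroxyl, to give 5-hydroxy-6-iodo-7-methoxy-2-methyl-4H-chromen-4-one F4. Stille coupling with Bu3SnCH2OH (Pd(PPh3)4, 1,4-dioxane, 90 °C) then gives 5-hydroxy-6-(hydroxymethyl)-7-methoxy-2-methyl-4H-chromen-4-one F5. On heating with 6 and catalytic TsOH, F5 loses water and enters the route at the quinone methide 10.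

Further compounds
F1 | step 3 | (R)-6-(2-hydroxypropyl)-2,4-dimethoxy-3-methylbenzoic acid | C[C@@H](O)Cc1cc(OC)c(C)c(OC)c1C(=O)O
F2 | step 7 | 5-hydroxy-7-methoxy-2-methyl-4-oxo-4H-chromene-6-carbaldehyde | COc1cc2oc(C)cc(=O)c2c(O)c1C=O
F3 | step 7 | diarylmethanol, (3R)-6,8-dihydroxy-5-[hydroxy(5-hydroxy-7-methoxy-2-methyl-4-oxo-4H-chromen-6-yl)methyl]-3,7-dimethylisochroman-1-one | COc1cc2oc(C)cc(=O)c2c(O)c1C(O)c1c(O)c(C)c(O)c2c1C[C@@H](C)OC2=O
F4 | step 6 | 5-hydroxy-6-iodo-7-methoxy-2-methyl-4H-chromen-4-one | COc1cc2oc(C)cc(=O)c2c(O)c1I
F5 | step 6 | 5-hydroxy-6-(hydroxymethyl)-7-methoxy-2-methyl-4H-chromen-4-one | COc1cc2oc(C)cc(=O)c2c(O)c1CO
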